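**Assumption:** (+)-aromadendrin (natural (2R,3R)-dihydrokaempferol), 4-hydroxy-2-iodobenzaldehyde and 1-[2,4-bis(benzyloxy)-6-hydroxyphenyl]ethan-1-one are bought; the target SMILES fixes no biaryl axis, so the axis is treated as freely rotating. The target is (2R,3R)-trans, the configuration of natural aromadendrin.

## Retrosynthetic overview

1. Target 13 ⇐ 12 ⇐ 11: acetate methanolysis, preceded by one hydrogenolysis that removes three benzyl ethers and a traceless iodine at C2' of flavone ring B.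
2. Key bond C8 (flavanonol ring A)–C3' (flavone ring B) ⇐ [3,3]-sigmatropic rearrangement of the O–I tethered aryloxy-λ3-iodane 10, formed from phenol 3 and iodane 9.
3. 3 ⇐ (+)-aromadendrin 1 (both stereocentres purchased) by peracetylation and selective 7-O-deacetylation.
4. 9 ⇐ 2'-iodoflavone 8 ⇐ chalcone 7 ⇐ aldehyde 5 + acetophenone 6.
5. Ring order: flavone ring C is the only ring built (step 5); the flavanonol rings come intact from 1; no ring is formed after the biaryl bond.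

## Route

**Step 1**
Reactants: 1 (+)-aromadendrin, (2R,3R)-3,5,7-trihydroxy-2-(4-hydroxyphenyl)chroman-4-one
Product: 2 (2R,3R)-2-(4-acetoxyphenyl)-4-oxochromane-3,5,7-triyl triacetate
Conditions: Ac2O (6 equiv), pyridine, DMAP (cat.), 0 °C → rt
Reagents that add atoms: acetic anhydride, CC(=O)OC(C)=O
Why: Exhaustive O-acylation of the three phenols and the secondary alcohol under mild amine base, which leaves the trans (2R,3R) centres of the dihydroflavonol untouched.

**Step 2**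
Reactants: 2 (2R,3R)-2-(4-acetoxyphenyl)-4-oxochromane-3,5,7-triyl triacetate
Product: 3 (2R,3R)-2-(4-acetoxyphenyl)-7-hydroxy-4-oxochromane-3,5-diyl diacetate
Conditions: PhSH (1.1 equiv), imidazole (0.3 equiv), NMP, 0 °C
Reagents that add atoms: none
Why: Chemoselective transacylation to the thiol: the 7-acetate, para to the C4 carbonyl, has the best phenoxide leaving group and is cleaved first, as in the known 7-O-deacetylation of flavonoid peracetates; no stereocentre is involved.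

**Step 3**
Reactants: 4 4-hydroxy-2-iodobenzaldehyde
Product: 5 4-(benzyloxy)-2-iodobenzaldehyde
Conditions: BnBr, K2CO3, DMF, rt
Reagents that add atoms: benzyl bromide, BrCc1ccccc1
Why: Williamson ether synthesis on an acidic para-formyl phenol.

**Step 4**
Reactants: 5 4-(benzyloxy)-2-iodobenzaldehyde; 6 1-[2,4-bis(benzyloxy)-6-hydroxyphenyl]ethan-1-one
Product: 7 (E)-1-[2,4-bis(benzyloxy)-6-hydroxyphenyl]-3-[4-(benzyloxy)-2-iodophenyl]prop-2-en-1-one
Conditions: KOH (50% aq.), EtOH–THF, rt, 24 h; then dilute HCl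
Reagents that add atoms: none
Why: Claisen–Schmidt aldol condensation of a non-enolisable aldehyde with the methyl ketone, E1cB dehydration giving the E-chalcone.

**Step 5**
Reactants: 7 (E)-chalcone
Product: 8 5,7-bis(benzyloxy)-2-[4-(benzyloxy)-2-iodophenyl]-4H-chromen-4-one
Conditions: I2 (0.1 equiv), DMSO, 120 °C, 2–3 h
Reagents that add atoms: none
Why: Oxidative cyclisation of a 2'-hydroxychalcone (oxa-Michael closure, α-iodination, HI loss) with DMSO as terminal oxidant builds flavone ring C; the aryl iodide is inert.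

**Step 6**
Reactants: 8 5,7-bis(benzyloxy)-2-[4-(benzyloxy)-2-iodophenyl]-4H-chromen-4-one
Product: 9 {5-(benzyloxy)-2-[5,7-bis(benzyloxy)-4-oxo-4H-chromen-2-yl]phenyl}-λ3-iodanediyl diacetate
Conditions: NaBO3·4H2O (10 equiv), AcOH, 45 °C
Reagents that add atoms: acetic acid, CC(=O)O
Why: Perborate in acetic acid oxidises an aryl iodide from monovalent to trivalent iodine and the diacetate is trapped by the solvent; the electron-poor chromone alkene and the benzyl ethers are not attacked under these mild conditions.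

**Step 7**
Reactants: 3 (2R,3R)-2-(4-acetoxyphenyl)-7-hydroxy-4-oxochromane-3,5-diyl diacetate; 9 flavonyl-λ3-iodanediyl diacetate
Product: 11 (2R,3R)-2-(4-acetoxyphenyl)-8-{6-(benzyloxy)-3-[5,7-bis(benzyloxy)-4-oxo-4H-chromen-2-yl]-2-iodophenyl}-7-hydroxy-4-oxochromane-3,5-diyl diacetate, via acetoxy(aryloxy)-λ3-iodane 10 (not isolated)
Conditions: CF3CO2H (2 equiv), CH2Cl2, −40 °C → rt (9 added slowly to 3, 1.3 equiv)
Reagents that add atoms: none
Why: Acid-promoted ligand exchange tethers O7 of 3 to trivalent iodine, and the array C8=C7–O–I–C2'=C3' of 10 undergoes a charge-accelerated [3,3]-sigmatropic rearrangement that forms the C8–C3' biaryl bond and leaves a monovalent iodine at C2' (C1' is blocked by the chromone, C6 is screened by the 5-acetoxy group), after which both rings rearomatise; C2 and C3 are remote and unchanged, and any atropisomers of 11 converge in step 8.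

**Step 8**
Reactants: 11 iodinated tri-O-benzyl biaryl triacetate
Product: 12 (2R,3R)-2-(4-acetoxyphenyl)-8-[5-(5,7-dihydroxy-4-oxo-4H-chromen-2-yl)-2-hydroxyphenyl]-7-hydroxy-4-oxochromane-3,5-diyl diacetate
Conditions: H2 (1 atm), 10% Pd/C, NaOAc (1.5 equiv), THF–MeOH, rt, monitored and stopped at full conversion
Reagents that add atoms: none
Why: Catalytic hydrogenolysis cleaves the three benzyl aryl ethers and the aryl C–I bond in one operation (NaOAc buffers HI), while the chromone C2=C3, the aryl ketone and the stereocentres survive at 1 atm and rt.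

**Step 9**
Reactants: 12 biflavonoid triacetate
Product: 13 (2R,3R)-8-[5-(5,7-dihydroxy-4-oxo-4H-chromen-2-yl)-2-hydroxyphenyl]-3,5,7-trihydroxy-2-(4-hydroxyphenyl)chroman-4-one (target)
Conditions: HCl (1.25 M in MeOH), rt → 35 °C; Sephadex LH-20
Reagents that add atoms: none
Why: Acid-catalysed transesterification removes the two phenolic acetates and the 3-acetate without the enolate or ring-opening pathways that epimerise C2/C3 of dihydroflavonols under base, so the purchased (2R,3R) configuration is delivered intact.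

## Compound list

1 | (+)-aromadendrin, (2R,3R)-3,5,7-trihydroxy-2-(4-hydroxyphenyl)chroman-4-one | O=C1c2c(O)cc(O)cc2O[C@H](c2ccc(O)cc2)[C@H]1O | starting material
2 | (2R,3R)-2-(4-acetoxyphenyl)-4-oxochromane-3,5,7-triyl triacetate | O=C1c2c(OC(C)=O)cc(OC(C)=O)cc2O[C@H](c2ccc(OC(C)=O)cc2)[C@H]1OC(C)=O | intermediate
3 | (2R,3R)-2-(4-acetoxyphenyl)-7-hydroxy-4-oxochromane-3,5-diyl diacetate | O=C1c2c(OC(C)=O)cc(O)cc2O[C@H](c2ccc(OC(C)=O)cc2)[C@H]1OC(C)=O | intermediate
4 | 4-hydroxy-2-iodobenzaldehyde | O=Cc1ccc(O)cc1I | starting material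
5 | 4-(benzyloxy)-2-iodobenzaldehyde | O=Cc1ccc(OCc2ccccc2)cc1I | intermediate
6 | 1-[2,4-bis(benzyloxy)-6-hydroxyphenyl]ethan-1-one | CC(=O)c1c(O)cc(OCc2ccccc2)cc1OCc1ccccc1 | starting material
7 | (E)-1-[2,4-bis(benzyloxy)-6-hydroxyphenyl]-3-[4-(benzyloxy)-2-iodophenyl]prop-2-en-1-one | O=C(/C=C/c1ccc(OCc2ccccc2)cc1I)c1c(O)cc(OCc2ccccc2)cc1OCc1ccccc1 | intermediate
8 | 5,7-bis(benzyloxy)-2-[4-(benzyloxy)-2-iodophenyl]-4H-chromen-4-one | O=c1cc(-c2ccc(OCc3ccccc3)cc2I)oc2cc(OCc3ccccc3)cc(OCc3ccccc3)c12 | intermediate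
9 | {5-(benzyloxy)-2-[5,7-bis(benzyloxy)-4-oxo-4H-chromen-2-yl]phenyl}-λ3-iodanediyl diacetate | CC(=O)OI(OC(C)=O)c1cc(OCc2ccccc2)ccc1-c1cc(=O)c2c(OCc3ccccc3)cc(OCc3ccccc3)cc2o1 | intermediate
10 | acetoxy(aryloxy)-λ3-iodane: iodine of 9 bonded to O7 of 3 in place of one acetate | O=C1c2c(OC(C)=O)cc(OI(OC(C)=O)c3cc(OCc4ccccc4)ccc3-c3cc(=O)c4c(OCc5ccccc5)cc(OCc5ccccc5)cc4o3)cc2O[C@H](c2ccc(OC(C)=O)cc2)[C@H]1OC(C)=O | intermediate (not isolated)
11 | (2R,3R)-2-(4-acetoxyphenyl)-8-{6-(benzyloxy)-3-[5,7-bis(benzyloxy)-4-oxo-4H-chromen-2-yl]-2-iodophenyl}-7-hydroxy-4-oxochromane-3,5-diyl diacetate | O=C1c2c(OC(C)=O)cc(O)c(-c3c(OCc4ccccc4)ccc(-c4cc(=O)c5c(OCc6ccccc6)cc(OCc6ccccc6)cc5o4)c3I)c2O[C@H](c2ccc(OC(C)=O)cc2)[C@H]1OC(C)=O | intermediate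
12 | (2R,3R)-2-(4-acetoxyphenyl)-8-[5-(5,7-dihydroxy-4-oxo-4H-chromen-2-yl)-2-hydroxyphenyl]-7-hydroxy-4-oxochromane-3,5-diyl diacetate | O=C1c2c(OC(C)=O)cc(O)c(-c3cc(-c4cc(=O)c5c(O)cc(O)cc5o4)ccc3O)c2O[C@H](c2ccc(OC(C)=O)cc2)[C@H]1OC(C)=O | intermediate
13 | (2R,3R)-8-[5-(5,7-dihydroxy-4-oxo-4H-chromen-2-yl)-2-hydroxyphenyl]-3,5,7-trihydroxy-2-(4-hydroxyphenyl)chroman-4-one | O=C1c2c(O)cc(O)c(-c3cc(-c4cc(=O)c5c(O)cc(O)cc5o4)ccc3O)c2O[C@H](c2ccc(O)cc2)[C@H]1O | target

## Count and risks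

Total steps: 9. Longest linear sequence: 7 (steps 3–9, from 4 to 13).

**Step 7 (most likely to fail).** The electron-poor, acid-like phenol 3 may be oxidised by trivalent iodine, may form a C-bound iodonium phenolate, or may rearrange to C6 instead of C8. The [3,3] coupling of aryl iodanes with phenols is precedented, but not on a substrate of this kind, and the TFA conditions are my choice rather than a literature procedure.

Fallback, setting out from 8 (with 3) and coming back at 12: the tether atom is changed from iodine to sulfur, so the phenol never meets an oxidising iodane. From 8, coupling with NaSMe (CuI, 1,10-phenanthroline, DMF, 80 °C) gives 5,7-bis(benzyloxy)-2-[4-(benzyloxy)-2-(methylsulfanyl)phenyl]-4H-chromen-4-one F1. One equivalent of mCPBA (CH2Cl2, −40 °C) gives the racemic sulfoxide 5,7-bis(benzyloxy)-2-[4-(benzyloxy)-2-(methylsulfinyl)phenyl]-4H-chromen-4-one F2. Activation of F2 with (CF3CO)2O in the presence of 3 (CH2Cl2, −40 °C → rt) brings about the sulfur-tethered [3,3]-sigmatropic shift to (2R,3R)-2-(4-acetoxyphenyl)-8-{6-(benzyloxy)-3-[5,7-bis(benzyloxy)-4-oxo-4H-chromen-2-yl]-2-(methylsulfanyl)phenyl}-7-hydroxy-4-oxochromane-3,5-diyl diacetate F3. Raney Ni under H2 (EtOH–THF, rt) then removes the methylsulfanyl group and the three benzyl ethers, arriving at 12.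

**Step 8.** The hindered aryl iodide may be reduced slowly, iodide may poison the catalyst, and the chromone C2=C3 may be over-reduced on long exposure.

Fallback, setting out from 11 and coming back at 12: the reductive step is split into two hydrogen-free operations. Radical chain deiodination (Bu3SnH, AIBN, toluene, 80 °C) gives (2R,3R)-2-(4-acetoxyphenyl)-8-{2-(benzyloxy)-5-[5,7-bis(benzyloxy)-4-oxo-4H-chromen-2-yl]phenyl}-7-hydroxy-4-oxochromane-3,5-diyl diacetate F4. Lewis-acid debenzylation (BCl3, pentamethylbenzene, CH2Cl2, −78 °C) then returns to 12.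

**Step 5.** HI formed during the I2/DMSO cyclisation can cleave the peri 5-benzyl ether at 120 °C.

Fallback, setting out from 5 (with 6) and coming back at 8: the chalcone route is replaced by a Baker–Venkataraman sequence. Pinnick oxidation of 5 (NaClO2, NaH2PO4, 2-methyl-2-butene, tBuOH–H2O) gives 4-(benzyloxy)-2-iodobenzoic acid F5. Esterification with the phenol of 6 (EDC·HCl, DMAP, CH2Cl2) gives 2-acetyl-3,5-bis(benzyloxy)phenyl 4-(benzyloxy)-2-iodobenzoate F6. O→C acyl transfer (KOH, pyridine, 50 °C) gives 1-[2,4-bis(benzyloxy)-6-hydroxyphenyl]-3-[4-(benzyloxy)-2-iodophenyl]propane-1,3-dione F7. Cyclodehydration (TsOH·H2O, toluene, 80 °C) closes ring C and returns to 8.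

## Further compounds

F1 | step 7 | 5,7-bis(benzyloxy)-2-[4-(benzyloxy)-2-(methylsulfanyl)phenyl]-4H-chromen-4-one | O=c1cc(-c2ccc(OCc3ccccc3)cc2SC)oc2cc(OCc3ccccc3)cc(OCc3ccccc3)c12
F2 | step 7 | 5,7-bis(benzyloxy)-2-[4-(benzyloxy)-2-(methylsulfinyl)phenyl]-4H-chromen-4-one (racemic at sulfur) | O=c1cc(-c2ccc(OCc3ccccc3)cc2S(C)=O)oc2cc(OCc3ccccc3)cc(OCc3ccccc3)c12
F3 | step 7 | (2R,3R)-2-(4-acetoxyphenyl)-8-{6-(benzyloxy)-3-[5,7-bis(benzyloxy)-4-oxo-4H-chromen-2-yl]-2-(methylsulfanyl)phenyl}-7-hydroxy-4-oxochromane-3,5-diyl diacetate | O=C1c2c(OC(C)=O)cc(O)c(-c3c(OCc4ccccc4)ccc(-c4cc(=O)c5c(OCc6ccccc6)cc(OCc6ccccc6)cc5o4)c3SC)c2O[C@H](c2ccc(OC(C)=O)cc2)[C@H]1OC(C)=O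
F4 | step 8 | (2R,3R)-2-(4-acetoxyphenyl)-8-{2-(benzyloxy)-5-[5,7-bis(benzyloxy)-4-oxo-4H-chromen-2-yl]phenyl}-7-hydroxy-4-oxochromane-3,5-diyl diacetate | O=C1c2c(OC(C)=O)cc(O)c(-c3cc(-c4cc(=O)c5c(OCc6ccccc6)cc(OCc6ccccc6)cc5o4)ccc3OCc3ccccc3)c2O[C@H](c2ccc(OC(C)=O)cc2)[C@H]1OC(C)=O
F5 | step 5 | 4-(benzyloxy)-2-iodobenzoic acid | OC(=O)c1ccc(OCc2ccccc2)cc1I
F6 | step 5 | 2-acetyl-3,5-bis(benzyloxy)phenyl 4-(benzyloxy)-2-iodobenzoate | CC(=O)c1c(OC(=O)c2ccc(OCc3ccccc3)cc2I)cc(OCc2ccccc2)cc1OCc1ccccc1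
F7 | step 5 | 1-[2,4-bis(benzyloxy)-6-hydroxyphenyl]-3-[4-(benzyloxy)-2-iodophenyl]propane-1,3-dione | O=C(CC(=O)c1ccc(OCc2ccccc2)cc1I)c1c(O)cc(OCc2ccccc2)cc1OCc1ccccc1
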